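## Analysis of the target

Compound 27 (C30H22O17) is a linear chain of five benzene rings, A to E, joined by four diaryl ether oxygens and carrying thirteen free hydroxyls. Ring A is a 2,4,6-trihydroxyphenyl group and ring E a 3,4,5-trihydroxyphenyl group. Ring B is 1,2,3,5-tetraoxygenated: B1 carries the oxygen to ring A, the neighbouring B2 the oxygen to ring C, B3 and B5 carry hydroxyls, and B4 and B6 carry hydrogen. Ring C has C1 (oxygen to ring B), hydroxyls at C3 and C5, and C4 (oxygen to ring D); ring D has D1 (oxygen to ring C), hydroxyls at D3 to D5, and D6 (oxygen to ring E). There is no stereocentre and the ether axes rotate freely, so the problem is purely one of regiochemistry. The pyrogallol units of rings D and E, and the polyphenol as a whole, oxidise easily in air, above all as phenolates, so the free hydroxyls should appear only in the last step. The difficulty is that thirteen oxygens of similar reactivity must be told apart, and that every ether bond sits on at least one carbon flanked by two oxygens (the ring A ipso carbon, B2, C4, D6), where electron-rich, doubly ortho-substituted rings couple poorly. The strategy rests on ring B: read from B1 it is a 2-aryloxy-3,5-dioxygenated phenol, which is the pattern obtained when a 4-aryloxy-3-alkoxycyclobutenone (B1 to B4, with the B2 oxygen attached) is joined to an alkoxyacetylene (B5 and B6).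

## Retrosynthetic reasoning

27 to 26. All thirteen O-alkyl bonds (eleven methyl, two ethyl) are cut in the last step. The two ethyl ethers on ring B are a consequence of the ring construction and need a Lewis-acid dealkylation in any case. Making every other hydroxyl a methyl ether lets one operation finish the synthesis and keeps the air-sensitive polyphenol out of all earlier steps.

26 to 19 and 25. The bond between the C4 oxygen of ring C and D1 is cut. This divides the molecule into an A–B–C half and a D–E half of similar size. The polarity is chosen so that the electron-rich, doubly flanked ring C is the phenol 19 and the ring D partner 25 is a bromide with a single ortho substituent. The forward step is a copper-catalysed O-arylation.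

25 to 23 and 24, then 23 to 21 to 20. The D6–O–E1 bond is cut to bromophenol 23 and boronic acid 24, so that an oxidative copper coupling at room temperature can make the ether while leaving the D1 bromine in place. The D6 hydroxyl of 23 is traced to a formyl group (21), and the formyl group to formylation of the symmetric bromide 20, whose two free positions are equivalent.

19 to 18 to 16 and 17. The C4 hydroxyl is masked as the only benzyl ether (18), removable by hydrogenolysis. The B1–O bond to ring A is then cut to phenol 16 and iodide 17. Phenol 16 has a single free hydroxyl, so the coupling needs no selectivity.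

16 to 11 and 8. Ring B is taken apart at B1–B6 and B4–B5, with B1–B2 opened and re-formed in the forward sense. This is the key disconnection. It reduces the crowded B2 ether, flanked on ring B by two oxygens, to the aryloxy substituent of a four-membered ring, and it delivers B1 as the only free hydroxyl. The forward reaction must join the cyclobutenone 11 and the ynol ether 8 with the ethoxy group of 8 ending at B5.

11 to 7 and 8. The cyclobutenone is cut across C1–C2 and C3–C4 into the ketene 10, derived from acid 7 through chloride 9, and a first molecule of 8. The same polarity that controls the key step places the ethoxy group at C3.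

7 to 4 and 5, then 4 to 2 to 1. The B2 carbon and the ketene carbon come from bromo ester 5. Phenol 4 comes from aldehyde 2 by peracid oxidation through formate 3, and 2 from 1 by benzylation. Ring C is therefore bought with its oxygen pattern complete and its C4 oxygen already differentiated.

## Alternatives that were turned down

Alternative 1: Ring C is cut at C1–C2 and C1–C6, so that five of its carbons come from the symmetric pyranone A2 and C1 comes from the ylide carbon of the aryloxymethylidene phosphorane A3, which already carries the ring B oxygen. In the forward step A2 is O-silylated to its pyrylium form, A3 adds at C2, the 2H-pyran opens to a dienal, and an intramolecular Wittig reaction closes ring C as the silyl ether A1.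
- For it: the B2–O–C1 ether again arises without any aryl–oxygen coupling. A2 is symmetric, so there is no regiochemical question. The C4 oxygen emerges as a silyl ether distinct from every other oxygen. On these two points it is at least as good as the chosen route, which relies on electronic control in the ketene–alkyne union and spends a benzyl group on C4.
- Against it: it constructs the one ring of 27 whose pattern can be bought, since 1 gives phenol 4 in two steps. Ring B, with its two neighbouring aryloxy carbons, must be supplied ready-made inside A3 and still joined to ring A by conventional coupling.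
- Mechanistic doubts: the non-stabilised α-aryloxy ylide is a strong base and may desilylate or deprotonate instead of adding. A second deprotonation is needed to regenerate the ylide after addition. Only one dienal geometry can close. Neither A2 nor A3 is commercial.
- Comparison: the chosen benzannulation builds the ring that cannot be bought, from two partners a few steps from commodity chemicals.

Alternative 2: Ring C is closed last at C3–C4 from the open-chain keto ester A5, which carries the A–B half as an enol aryl ether at the future C1 and the D–E half as an aryloxymethyl ketone at the future C4. A strong hindered amide base deprotonates the aryloxymethyl carbon, the enolate attacks the cis ester in a Dieckmann-type condensation, and tautomerisation gives the resorcinol A4.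
- For it: it is the most convergent plan. Both ether oxygens of ring C are attached by alkylation or conjugate addition and not by aryl coupling. On convergence, and in avoiding the C4 ether coupling (step 11 here), it is stronger than the chosen route.
- Against it: the methylene between the enol ether carbon and the ester is activated by both the ester and the vinylogous ketone, and is more acidic than the aryloxymethyl carbon. Deprotonation there leads to double-bond isomerisation and to expulsion of the A–B phenoxide from the vinylogous ester instead of cyclisation. Only the isomer with ketone and ester arms cis can close.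
- Further cost: the two halves still require the hindered A–B and D–E ethers, and the A–B half needs a free hydroxyl at B2 between two oxygens. That is the very problem the chosen key step solves by making ring B around the B2 oxygen.
- Comparison: the chosen route accepts one late copper coupling and in exchange has a two-component key step with no competing enolisation.

Alternative 3: Ring D is cut at D1–D2 back to the squarate-derived cyclobutenone A7, which bears the ring E aryloxy group, two methoxy groups and a 1-ethoxyethenyl group. Thermolysis opens A7 to a dienylketene, whose 6π closure and tautomerisation give the phenol A6 with the D6–O–ring E ether in place (a Moore-type rearrangement).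
- For it: it builds the most heavily oxygenated ring, with every oxygen placed by the four-membered template. The ring-forming event is unimolecular and so is free of ketene dimerisation. In reliability of the ring closure itself it is stronger than the chosen bimolecular benzannulation.
- Against it: the pattern of ring D is reached here in three conventional steps from 20, so little is gained. A6 emerges as a phenol at D1, so ring C would have to be the electrophile at C4, a carbon flanked by two alkoxy groups and para to an oxygen, the worst polarity for this ether. Ring B, with its vicinal aryloxy carbons, would be left entirely to classical coupling.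
- Further doubt: the organometallic addition to a mixed squarate must choose between two different carbonyl groups and can displace the aryloxide.
- Comparison: the chosen route places its ring construction where conventional chemistry is weakest, at ring B.

Key step: step 5

Remark on the chemistry: 27 has no stereocentre, so its SMILES defines it fully. Compounds 11, 13 and 15 are racemic and their stereocentres vanish on aromatisation.

## Route

Step 1
Reactants: 1 syringaldehyde (4-hydroxy-3,5-dimethoxybenzaldehyde)
Product: 2 4-(benzyloxy)-3,5-dimethoxybenzaldehyde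
Conditions: BnBr, K2CO3, DMF, 60 °C
Reagents that add atoms: benzyl bromide, BrCc1ccccc1
Why: Williamson O-benzylation of the acidic, doubly ortho-substituted phenol under carbonate conditions; the benzyl ether marks the future C4 oxygen of ring C against all methyl and ethyl ethers and is removable by hydrogenolysis.

Step 2
Reactants: 2 4-(benzyloxy)-3,5-dimethoxybenzaldehyde
Product: 4 4-(benzyloxy)-3,5-dimethoxyphenol, via aryl formate 3 (not isolated)
Conditions: mCPBA, CH2Cl2, 0 °C to rt; then K2CO3 (cat.), MeOH, rt
Reagents that add atoms: mCPBA (3-chloroperoxybenzoic acid), OOC(=O)c1cccc(Cl)c1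
Why: Baeyer–Villiger (Dakin-type) oxidation: the electron-rich aryl group migrates in the peracid adduct to give formate 3, which is methanolysed in the same flask; the formyl carbon is thereby replaced by the C1 oxygen of ring C.

Step 3
Reactants: 4 4-(benzyloxy)-3,5-dimethoxyphenol; 5 ethyl bromoacetate
Product: 7 [4-(benzyloxy)-3,5-dimethoxyphenoxy]acetic acid, via ethyl ester 6 (not isolated)
Conditions: K2CO3, acetone, reflux; then NaOH, H2O/EtOH, rt; then HCl (aq.)
Reagents that add atoms: sodium hydroxide (one carboxyl oxygen), [Na+].[OH-]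
Why: Williamson alkylation of the unhindered phenoxide with the α-bromo ester (SN2 at a primary, carbonyl-activated carbon), followed by saponification of ester 6 without isolation; the methylene group of 7 is the future B2 carbon.

Step 4
Reactants: 7 [4-(benzyloxy)-3,5-dimethoxyphenoxy]acetic acid; 8 ethoxyacetylene
Product: 11 4-[4-(benzyloxy)-3,5-dimethoxyphenoxy]-3-ethoxycyclobut-2-en-1-one (racemic), via acid chloride 9 (not isolated), via aryloxyketene 10 (not isolated)
Conditions: (COCl)2, DMF (cat.), CH2Cl2, 0 °C to rt, evaporate; then 8 (3 equiv), Et3N, Et2O, 0 °C to rt, slow addition of 9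
Reagents that add atoms: none
Why: Et3N dehydrochlorinates 9 to aryloxyketene 10, which the excess electron-rich ynol ether intercepts in a ketene–alkyne [2+2] cycloaddition; the unsubstituted alkyne carbon bonds to the ketene carbonyl carbon, so ethoxy ends at C3 and aryloxy at C4. The C4 stereocentre forms racemic and is lost in step 5.

Step 5
Reactants: 11 4-[4-(benzyloxy)-3,5-dimethoxyphenoxy]-3-ethoxycyclobut-2-en-1-one; 8 ethoxyacetylene
Product: 16 2-[4-(benzyloxy)-3,5-dimethoxyphenoxy]-3,5-diethoxyphenol, via vinylketene 12 (not isolated), via vinylcyclobutenone 13 (not isolated), via dienylketene 14 (not isolated), via cyclohexadienone 15 (not isolated)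
Conditions: 8 (4 equiv), toluene, 80–100 °C, sealed tube; then K2CO3, MeOH, rt
Reagents that add atoms: none
Why: On heating, 11 undergoes reversible conrotatory 4π ring opening, the C4 aryloxy donor turning outward, to the aryloxy(ethoxy)vinylketene 12. The ketene C=C bond of 12 adds the ynol ether 8 in a [2+2] cycloaddition: the nucleophilic unsubstituted alkyne carbon bonds to the ketene carbonyl carbon (B1–B6) and the ethoxy-bearing carbon to the ketene α-carbon (B4–B5), giving 13. A second 4π opening of 13 gives dienylketene 14, and ring B closes by thermal disrotatory 6π electrocyclisation of 14, which re-forms B1–B2 and gives cyclohexadienone 15; this tautomerises to phenol 16. The closest known reaction type is the Danheiser benzannulation of cyclobutenones with alkoxy- and siloxyacetylenes to resorcinol monoethers. No stereocentre survives: the racemic sp3 carbons of 11, 13 and 15 all become aromatic carbons. The selectivity needed is the regiochemistry of the ketene–alkyne union, secured by the matched polarity of the electrophilic ketene carbon and the nucleophilic β-carbon of the ynol ether, which puts the new ethoxy group at B5 and the free hydroxyl at B1. The isomer of 14 with the wrong geometry at its central double bond can return to 13 and is funnelled through. Excess 8 is meant to outrun ketene dimerisation, and the final methanolysis cleaves any aryl ester formed when 16 is acylated by a ketene.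

Step 6
Reactants: 16 2-[4-(benzyloxy)-3,5-dimethoxyphenoxy]-3,5-diethoxyphenol; 17 2-iodo-1,3,5-trimethoxybenzene
Product: 18 2-[4-(benzyloxy)-3,5-dimethoxyphenoxy]-1,5-diethoxy-3-(2,4,6-trimethoxyphenoxy)benzene
Conditions: CuI (20 mol %), picolinic acid (40 mol %), K3PO4, DMSO, 100 °C, Ar
Reagents that add atoms: none
Why: Ullmann-type copper-catalysed O-arylation with a picolinate ligand system suited to ortho-substituted phenols and hindered aryl iodides; the iodide is chosen because ring A is electron-rich and doubly ortho-substituted. B1–OH is the only free hydroxyl of 16, so no selectivity is required.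

Step 7
Reactants: 18 2-[4-(benzyloxy)-3,5-dimethoxyphenoxy]-1,5-diethoxy-3-(2,4,6-trimethoxyphenoxy)benzene
Product: 19 4-[2,4-diethoxy-6-(2,4,6-trimethoxyphenoxy)phenoxy]-2,6-dimethoxyphenol
Conditions: H2 (1 atm), 10% Pd/C, EtOAc/EtOH, rt
Reagents that add atoms: none
Why: Hydrogenolysis of the single benzyl ether; methyl, ethyl and diaryl ethers are inert and no halogen is present, so only the C4 hydroxyl of ring C is released.

Step 8
Reactants: 20 5-bromo-1,2,3-trimethoxybenzene
Product: 21 6-bromo-2,3,4-trimethoxybenzaldehyde
Conditions: Cl2CHOMe, TiCl4, CH2Cl2, −10 to 0 °C; then H2O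
Reagents that add atoms: dichloromethyl methyl ether, COC(Cl)Cl; water, O
Why: Rieche formylation (electrophilic aromatic substitution by the oxocarbenium ion generated with TiCl4); the two free positions of 20 are equivalent, each para to one methoxy and ortho to another, so only one aldehyde can form. The formyl group is the masked D6 hydroxyl and the bromine marks D1.

Step 9
Reactants: 21 6-bromo-2,3,4-trimethoxybenzaldehyde
Product: 23 6-bromo-2,3,4-trimethoxyphenol, via aryl formate 22 (not isolated)
Conditions: mCPBA, CH2Cl2, rt; then K2CO3 (cat.), MeOH, rt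
Reagents that add atoms: mCPBA (3-chloroperoxybenzoic acid), OOC(=O)c1cccc(Cl)c1
Why: Baeyer–Villiger (Dakin-type) oxidation; methoxy groups ortho and para to the formyl group favour aryl migration to formate 22, and methanolysis gives the phenol with the aryl bromide untouched.

Step 10
Reactants: 23 6-bromo-2,3,4-trimethoxyphenol; 24 (3,4,5-trimethoxyphenyl)boronic acid
Product: 25 1-bromo-3,4,5-trimethoxy-2-(3,4,5-trimethoxyphenoxy)benzene
Conditions: Cu(OAc)2 (1 equiv), pyridine, 4 Å MS, CH2Cl2, air, rt
Reagents that add atoms: none
Why: Chan–Lam oxidative coupling of a phenol with an arylboronic acid, mediated by divalent copper at room temperature; it forms the D6–O–E1 ether without engaging the aryl bromide, and the boronic acid is unhindered and electron-rich, the favourable case even for a doubly ortho-substituted phenol.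

Step 11
Reactants: 19 4-[2,4-diethoxy-6-(2,4,6-trimethoxyphenoxy)phenoxy]-2,6-dimethoxyphenol; 25 1-bromo-3,4,5-trimethoxy-2-(3,4,5-trimethoxyphenoxy)benzene
Product: 26 2-{4-[3,4,5-trimethoxy-2-(3,4,5-trimethoxyphenoxy)phenoxy]-3,5-dimethoxyphenoxy}-1,5-diethoxy-3-(2,4,6-trimethoxyphenoxy)benzene
Conditions: CuI (30 mol %), picolinic acid (60 mol %), K3PO4, DMSO, 110 °C, Ar (degassed)
Reagents that add atoms: none
Why: Ullmann-type copper-catalysed O-arylation uniting the two halves; the nucleophile is the electron-rich phenoxide of 19 and the bromide 25 has only one ortho substituent, the better of the two possible polarities for this hindered ether. Air is excluded because the phenoxide of 19 is oxidisable.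

Step 12
Reactants: 26 2-{4-[3,4,5-trimethoxy-2-(3,4,5-trimethoxyphenoxy)phenoxy]-3,5-dimethoxyphenoxy}-1,5-diethoxy-3-(2,4,6-trimethoxyphenoxy)benzene
Product: 27 2-(2-{3,5-dihydroxy-4-[3,4,5-trihydroxy-2-(3,4,5-trihydroxyphenoxy)phenoxy]phenoxy}-3,5-dihydroxyphenoxy)benzene-1,3,5-triol
Conditions: BBr3 (excess), CH2Cl2, −78 °C to rt; then MeOH, H2O (degassed), Ar
Reagents that add atoms: none
Why: Lewis-acid dealkylation: BBr3 coordinates each alkyl aryl ether oxygen and bromide removes the methyl or ethyl group by SN2, while the diaryl ether bonds offer no sp3 carbon and survive; hydrolysis of the aryl borates with exclusion of air releases the thirteen hydroxyls.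

## Compound list

1 | syringaldehyde (4-hydroxy-3,5-dimethoxybenzaldehyde) | COc1cc(C=O)cc(OC)c1O | starting material
2 | 4-(benzyloxy)-3,5-dimethoxybenzaldehyde | COc1cc(C=O)cc(OC)c1OCc1ccccc1 | intermediate
3 | 4-(benzyloxy)-3,5-dimethoxyphenyl formate | COc1cc(OC=O)cc(OC)c1OCc1ccccc1 | intermediate (not isolated)
4 | 4-(benzyloxy)-3,5-dimethoxyphenol | COc1cc(O)cc(OC)c1OCc1ccccc1 | intermediate
5 | ethyl bromoacetate | CCOC(=O)CBr | starting material
6 | ethyl [4-(benzyloxy)-3,5-dimethoxyphenoxy]acetate | CCOC(=O)COc1cc(OC)c(OCc2ccccc2)c(OC)c1 | intermediate (not isolated)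
7 | [4-(benzyloxy)-3,5-dimethoxyphenoxy]acetic acid | OC(=O)COc1cc(OC)c(OCc2ccccc2)c(OC)c1 | intermediate
8 | ethoxyacetylene | C#COCC | starting material
9 | [4-(benzyloxy)-3,5-dimethoxyphenoxy]acetyl chloride | ClC(=O)COc1cc(OC)c(OCc2ccccc2)c(OC)c1 | intermediate (not isolated)
10 | 2-[4-(benzyloxy)-3,5-dimethoxyphenoxy]ethen-1-one (aryloxyketene) | O=C=COc1cc(OC)c(OCc2ccccc2)c(OC)c1 | intermediate (not isolated)
11 | 4-[4-(benzyloxy)-3,5-dimethoxyphenoxy]-3-ethoxycyclobut-2-en-1-one (racemic) | O=C1C=C(OCC)C1Oc1cc(OC)c(OCc2ccccc2)c(OC)c1 | intermediate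
12 | (3Z)-4-[4-(benzyloxy)-3,5-dimethoxyphenoxy]-3-ethoxybuta-1,3-dien-1-one | O=C=C/C(OCC)=C/Oc1cc(OC)c(OCc2ccccc2)c(OC)c1 | intermediate (not isolated)
13 | 4-{(Z)-2-[4-(benzyloxy)-3,5-dimethoxyphenoxy]-1-ethoxyethenyl}-3-ethoxycyclobut-2-en-1-one (racemic) | O=C1C=C(OCC)C1/C(OCC)=C/Oc1cc(OC)c(OCc2ccccc2)c(OC)c1 | intermediate (not isolated)
14 | (3E,5Z)-6-[4-(benzyloxy)-3,5-dimethoxyphenoxy]-3,5-diethoxyhexa-1,3,5-trien-1-one | O=C=C/C(OCC)=C\C(OCC)=C\Oc1cc(OC)c(OCc2ccccc2)c(OC)c1 | intermediate (not isolated)
15 | 6-[4-(benzyloxy)-3,5-dimethoxyphenoxy]-3,5-diethoxycyclohexa-2,4-dien-1-one (racemic) | O=C1C=C(OCC)C=C(OCC)C1Oc1cc(OC)c(OCc2ccccc2)c(OC)c1 | intermediate (not isolated)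
16 | 2-[4-(benzyloxy)-3,5-dimethoxyphenoxy]-3,5-diethoxyphenol | CCOc1cc(O)c(Oc2cc(OC)c(OCc3ccccc3)c(OC)c2)c(OCC)c1 | intermediate
17 | 2-iodo-1,3,5-trimethoxybenzene | COc1cc(OC)c(I)c(OC)c1 | starting material
18 | 2-[4-(benzyloxy)-3,5-dimethoxyphenoxy]-1,5-diethoxy-3-(2,4,6-trimethoxyphenoxy)benzene | CCOc1cc(Oc2c(OC)cc(OC)cc2OC)c(Oc2cc(OC)c(OCc3ccccc3)c(OC)c2)c(OCC)c1 | intermediate
19 | 4-[2,4-diethoxy-6-(2,4,6-trimethoxyphenoxy)phenoxy]-2,6-dimethoxyphenol | CCOc1cc(Oc2c(OC)cc(OC)cc2OC)c(Oc2cc(OC)c(O)c(OC)c2)c(OCC)c1 | intermediate
20 | 5-bromo-1,2,3-trimethoxybenzene | COc1cc(Br)cc(OC)c1OC | starting material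
21 | 6-bromo-2,3,4-trimethoxybenzaldehyde | COc1cc(Br)c(C=O)c(OC)c1OC | intermediate
22 | 6-bromo-2,3,4-trimethoxyphenyl formate | COc1cc(Br)c(OC=O)c(OC)c1OC | intermediate (not isolated)
23 | 6-bromo-2,3,4-trimethoxyphenol | COc1cc(Br)c(O)c(OC)c1OC | intermediate
24 | (3,4,5-trimethoxyphenyl)boronic acid | COc1cc(B(O)O)cc(OC)c1OC | starting material
25 | 1-bromo-3,4,5-trimethoxy-2-(3,4,5-trimethoxyphenoxy)benzene | COc1cc(Br)c(Oc2cc(OC)c(OC)c(OC)c2)c(OC)c1OC | intermediate
26 | 2-{4-[3,4,5-trimethoxy-2-(3,4,5-trimethoxyphenoxy)phenoxy]-3,5-dimethoxyphenoxy}-1,5-diethoxy-3-(2,4,6-trimethoxyphenoxy)benzene | CCOc1cc(Oc2c(OC)cc(OC)cc2OC)c(Oc2cc(OC)c(Oc3cc(OC)c(OC)c(OC)c3Oc3cc(OC)c(OC)c(OC)c3)c(OC)c2)c(OCC)c1 | intermediate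
27 | 2-(2-{3,5-dihydroxy-4-[3,4,5-trihydroxy-2-(3,4,5-trihydroxyphenoxy)phenoxy]phenoxy}-3,5-dihydroxyphenoxy)benzene-1,3,5-triol | Oc1cc(O)c(Oc2cc(O)cc(O)c2Oc2cc(O)c(Oc3cc(O)c(O)c(O)c3Oc3cc(O)c(O)c(O)c3)c(O)c2)c(O)c1 | target

## Step count and uncertain steps

Total: 12 steps. Longest linear sequence: 9 steps (steps 1 to 7, 11 and 12, from 1). The D–E fragment takes 3 steps (8 to 10) before the union.

Step 5 (key step). The vinylogous-ester stabilisation of 11 may raise the temperature needed for ring opening to the range where the ynol ether fragments thermally to ketene and ethylene. The alkyne would then be consumed, and the electron-rich vinylketene would be lost by dimerisation or by acylating the product phenol. The fallback gives up the ring construction and takes ring B from an aromatic aldehyde. Commercial 3,5-dihydroxybenzaldehyde would be ethylated (EtI, K2CO3, DMF) to 3,5-diethoxybenzaldehyde F1 and brominated next to the formyl group (NBS, MeCN) to 2-bromo-3,5-diethoxybenzaldehyde F2. Setting out from phenol 4, copper-catalysed coupling with F2 (CuI, picolinic acid, K3PO4, DMSO), whose bromide is activated by the ortho formyl group, should give 2-[4-(benzyloxy)-3,5-dimethoxyphenoxy]-3,5-diethoxybenzaldehyde F3. Baeyer–Villiger oxidation (mCPBA) to 2-[4-(benzyloxy)-3,5-dimethoxyphenoxy]-3,5-diethoxyphenyl formate F4 and methanolysis would come back to the route at 16.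

Step 4. The amine used to make the ketene can also catalyse its dimerisation. The very electron-rich ring can be acylated intramolecularly by the acid chloride. The vinylogous ester of 11 can hydrolyse during isolation. The fallback avoids both the aryloxyketene and the isolated cyclobutenone by generating the vinylketene from an unsaturated acid chloride. Ethyl 4-chloroacetoacetate and triethyl orthoformate (acid catalysis) would give ethyl (2E)-4-chloro-3-ethoxybut-2-enoate F5. Setting out from phenol 4, alkylation with F5 (K2CO3, DMF) should give ethyl (2E)-4-[4-(benzyloxy)-3,5-dimethoxyphenoxy]-3-ethoxybut-2-enoate F6. Saponification (LiOH) would give (2E)-4-[4-(benzyloxy)-3,5-dimethoxyphenoxy]-3-ethoxybut-2-enoic acid F7, and oxalyl chloride would give (2E)-4-[4-(benzyloxy)-3,5-dimethoxyphenoxy]-3-ethoxybut-2-enoyl chloride F8. 1,4-Dehydrochlorination of F8 with Et3N in the presence of excess 8 in warm toluene should produce vinylketene 12 directly, which enters the cascade of step 5 and comes back to the route at 16.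

Step 6. Oxidative addition to the electron-rich, doubly ortho-methoxylated iodide is slow, so reduction of the iodide to the arene may outrun ether formation and leave the phenol unchanged. The fallback replaces the iodide by an electronically activated ring and adjusts the oxidation state afterwards. Setting out from 16, coupling with commercial 4-bromo-3,5-dimethoxybenzaldehyde (CuI, picolinic acid, K3PO4, DMSO) should give 4-{2-[4-(benzyloxy)-3,5-dimethoxyphenoxy]-3,5-diethoxyphenoxy}-3,5-dimethoxybenzaldehyde F9. Baeyer–Villiger oxidation would give 4-{2-[4-(benzyloxy)-3,5-dimethoxyphenoxy]-3,5-diethoxyphenoxy}-3,5-dimethoxyphenyl formate F10, and methanolysis 4-{2-[4-(benzyloxy)-3,5-dimethoxyphenoxy]-3,5-diethoxyphenoxy}-3,5-dimethoxyphenol F11. O-Methylation (MeI, K2CO3) comes back to the route at 18.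

Step 11. Both partners are electron-rich and the new ether carries three ortho substituents. Slow coupling would leave time for reduction of the bromide and for oxidative degradation of the phenoxide of 19, with loss of its para aryloxy group. The fallback builds the D–E unit on ring C in linear fashion from the same building blocks. Setting out from 19, coupling with aldehyde 21, whose bromide is activated by the ortho formyl group, should give 6-{4-[2,4-diethoxy-6-(2,4,6-trimethoxyphenoxy)phenoxy]-2,6-dimethoxyphenoxy}-2,3,4-trimethoxybenzaldehyde F12. Baeyer–Villiger oxidation would give 6-{4-[2,4-diethoxy-6-(2,4,6-trimethoxyphenoxy)phenoxy]-2,6-dimethoxyphenoxy}-2,3,4-trimethoxyphenyl formate F13, and methanolysis 6-{4-[2,4-diethoxy-6-(2,4,6-trimethoxyphenoxy)phenoxy]-2,6-dimethoxyphenoxy}-2,3,4-trimethoxyphenol F14. Chan–Lam coupling of F14 with boronic acid 24 (Cu(OAc)2, pyridine, air) comes back to the route at 26.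

Step 12. Thirteen ethers must be cleaved, the ethyl ethers more slowly than the methyl ethers, so dealkylation may stop short. The free polyphenol may also oxidise during work-up and chromatography. The fallback isolates the product as a stable derivative. Setting out from 26, the crude product of the BBr3 reaction would be acetylated directly (Ac2O, pyridine) to the trideca-acetate of 27, F15, which can be purified on silica and separated from under-dealkylated material. Acid-catalysed methanolysis (HCl in degassed MeOH, Ar) then comes back to the route at 27.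

## Further compounds

F1 | step 5 | 3,5-diethoxybenzaldehyde | CCOc1cc(C=O)cc(OCC)c1
F2 | step 5 | 2-bromo-3,5-diethoxybenzaldehyde | CCOc1cc(OCC)c(Br)c(C=O)c1
F3 | step 5 | 2-[4-(benzyloxy)-3,5-dimethoxyphenoxy]-3,5-diethoxybenzaldehyde | CCOc1cc(OCC)c(Oc2cc(OC)c(OCc3ccccc3)c(OC)c2)c(C=O)c1
F4 | step 5 | 2-[4-(benzyloxy)-3,5-dimethoxyphenoxy]-3,5-diethoxyphenyl formate | CCOc1cc(OCC)c(Oc2cc(OC)c(OCc3ccccc3)c(OC)c2)c(OC=O)c1
F5 | step 4 | ethyl (2E)-4-chloro-3-ethoxybut-2-enoate | CCOC(=O)/C=C(\CCl)OCC
F6 | step 4 | ethyl (2E)-4-[4-(benzyloxy)-3,5-dimethoxyphenoxy]-3-ethoxybut-2-enoate | CCOC(=O)/C=C(\COc1cc(OC)c(OCc2ccccc2)c(OC)c1)OCC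
F7 | step 4 | (2E)-4-[4-(benzyloxy)-3,5-dimethoxyphenoxy]-3-ethoxybut-2-enoic acid | OC(=O)/C=C(\COc1cc(OC)c(OCc2ccccc2)c(OC)c1)OCC
F8 | step 4 | (2E)-4-[4-(benzyloxy)-3,5-dimethoxyphenoxy]-3-ethoxybut-2-enoyl chloride | ClC(=O)/C=C(\COc1cc(OC)c(OCc2ccccc2)c(OC)c1)OCC
F9 | step 6 | 4-{2-[4-(benzyloxy)-3,5-dimethoxyphenoxy]-3,5-diethoxyphenoxy}-3,5-dimethoxybenzaldehyde | CCOc1cc(Oc2c(OC)cc(C=O)cc2OC)c(Oc2cc(OC)c(OCc3ccccc3)c(OC)c2)c(OCC)c1
F10 | step 6 | 4-{2-[4-(benzyloxy)-3,5-dimethoxyphenoxy]-3,5-diethoxyphenoxy}-3,5-dimethoxyphenyl formate | CCOc1cc(Oc2c(OC)cc(OC=O)cc2OC)c(Oc2cc(OC)c(OCc3ccccc3)c(OC)c2)c(OCC)c1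
F11 | step 6 | 4-{2-[4-(benzyloxy)-3,5-dimethoxyphenoxy]-3,5-diethoxyphenoxy}-3,5-dimethoxyphenol | CCOc1cc(Oc2c(OC)cc(O)cc2OC)c(Oc2cc(OC)c(OCc3ccccc3)c(OC)c2)c(OCC)c1
F12 | step 11 | 6-{4-[2,4-diethoxy-6-(2,4,6-trimethoxyphenoxy)phenoxy]-2,6-dimethoxyphenoxy}-2,3,4-trimethoxybenzaldehyde | CCOc1cc(Oc2c(OC)cc(OC)cc2OC)c(Oc2cc(OC)c(Oc3cc(OC)c(OC)c(OC)c3C=O)c(OC)c2)c(OCC)c1
F13 | step 11 | 6-{4-[2,4-diethoxy-6-(2,4,6-trimethoxyphenoxy)phenoxy]-2,6-dimethoxyphenoxy}-2,3,4-trimethoxyphenyl formate | CCOc1cc(Oc2c(OC)cc(OC)cc2OC)c(Oc2cc(OC)c(Oc3cc(OC)c(OC)c(OC)c3OC=O)c(OC)c2)c(OCC)c1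
F14 | step 11 | 6-{4-[2,4-diethoxy-6-(2,4,6-trimethoxyphenoxy)phenoxy]-2,6-dimethoxyphenoxy}-2,3,4-trimethoxyphenol | CCOc1cc(Oc2c(OC)cc(OC)cc2OC)c(Oc2cc(OC)c(Oc3cc(OC)c(OC)c(OC)c3O)c(OC)c2)c(OCC)c1
F15 | step 12 | trideca-O-acetate of 27 | CC(=O)Oc1cc(OC(C)=O)c(Oc2cc(OC(C)=O)cc(OC(C)=O)c2Oc2cc(OC(C)=O)c(Oc3cc(OC(C)=O)c(OC(C)=O)c(OC(C)=O)c3Oc3cc(OC(C)=O)c(OC(C)=O)c(OC(C)=O)c3)c(OC(C)=O)c2)c(OC(C)=O)c1
A1 | alternative 1 | {4-[2-(benzyloxy)-4,6-dimethoxyphenoxy]-2,6-dimethoxyphenoxy}(tert-butyl)dimethylsilane | COc1cc(Oc2c(OC)cc(OC)cc2OCc2ccccc2)cc(OC)c1O[Si](C)(C)C(C)(C)C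
A2 | alternative 1 | 3,5-dimethoxy-4H-pyran-4-one | COC1=COC=C(OC)C1=O
A3 | alternative 1 | {[2-(benzyloxy)-4,6-dimethoxyphenoxy]methylidene}(triphenyl)-λ5-phosphane | COc1cc(OC)c(OC=P(c2ccccc2)(c2ccccc2)c2ccccc2)c(OCc2ccccc2)c1
A4 | alternative 2 | 5-[2,4-dimethoxy-6-(2,4,6-trimethoxyphenoxy)phenoxy]-2-[3,4,5-trimethoxy-2-(3,4,5-trimethoxyphenoxy)phenoxy]benzene-1,3-diol | Oc1cc(Oc2c(OC)cc(OC)cc2Oc2c(OC)cc(OC)cc2OC)cc(O)c1Oc1cc(OC)c(OC)c(OC)c1Oc1cc(OC)c(OC)c(OC)c1
A5 | alternative 2 | methyl (3E)-3-[2,4-dimethoxy-6-(2,4,6-trimethoxyphenoxy)phenoxy]-5-oxo-6-[3,4,5-trimethoxy-2-(3,4,5-trimethoxyphenoxy)phenoxy]hex-3-enoate | COC(=O)C/C(Oc1c(OC)cc(OC)cc1Oc1c(OC)cc(OC)cc1OC)=C\C(=O)COc1cc(OC)c(OC)c(OC)c1Oc1cc(OC)c(OC)c(OC)c1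
A6 | alternative 3 | 5-ethoxy-3,4-dimethoxy-2-(3,4,5-trimethoxyphenoxy)phenol | CCOc1cc(O)c(Oc2cc(OC)c(OC)c(OC)c2)c(OC)c1OC
A7 | alternative 3 | 4-(1-ethoxyethenyl)-3,4-dimethoxy-2-(3,4,5-trimethoxyphenoxy)cyclobut-2-en-1-one (racemic) | C=C(OCC)C1(OC)C(OC)=C(Oc2cc(OC)c(OC)c(OC)c2)C1=O
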